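**Retrosynthetic overview**

1. Numbering (kaurane): ring A = C1–C5 and C10 (C19 carboxyl and C18 methyl on C4, C6 carboxyl on C5, C20 methyl on C10); C9 = CH joining the rings; ring C = C8, C9, C11 (ketone), C12, C13, C14; C7 = CHO on quaternary C8; ring D = C8–C14–C13–C16(=C17)–C15.
2. Endgame: the C11 ketone comes from a C11 carbinol that is released, together with the C6 acid, from a temporary six-membered lactone (C6–O–C11–C9–C10–C5); C19 is unmasked from a 2-(trimethylsilyl)ethyl ester.
3. Key disconnection: C9–C10 and then C8–C15 in one radical–polar crossover cascade of oxalate 23. The feature used: the C6 carboxyl and the C11 oxygen are 1,5-related across C5–C10–C9, so their ester delivers a C10 radical to C9 on the face of O11; C8 and C13 are 1,3-related on ring C, so the enolate formed at C8 reaches the allylic chloride (C15) carried by C13.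
4. Oxalate 23 comes from ring-A anhydride 18 (C4 by asymmetric conjugate addition, C5 by aldol/lactonization, C10 by methylenation/hydration) and ring-C hydroxy enal 8 (C13 by asymmetric 1,4-addition, C11–O by epoxidation, C7 by Wittig homologation).
5. Ring order: rings C and A are carried in from cyclohexenones; the temporary lactone and then ring D (closing the bicyclo[3.2.1]octane) form in the key step; the lactone is opened at the end.

Key step: step 15

Remark (assumption): the ligand enantiomers in steps 1 and 5 are taken to be those that give the drawn (R) centres; the configuration of the carbinol/oxalate carbon (C10) in 15–23 is immaterial because it becomes a planar radical.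

**Route**

Step 1
Reactants: 1 cyclohex-2-en-1-one; 2 isopropenylboronic acid pinacol ester
Product: 3 (R)-3-(prop-1-en-2-yl)cyclohexan-1-one
Conditions: [Rh(cod)Cl]2 (1.5 mol %), (R)-BINAP (3.3 mol %), KOH (0.5 equiv), dioxane/H2O, 30 °C
Reagents that add atoms: none
Why: Hayashi–Miyaura rhodium-catalysed asymmetric 1,4-addition of an alkenylboronate, in which the BINAP ligand selects the enone face and so sets the future C13 centre.

Step 2
Reactants: 3 (R)-3-(prop-1-en-2-yl)cyclohexan-1-one
Product: 5 (R)-5-(prop-1-en-2-yl)cyclohex-2-en-1-one, via silyl enol ether 4 (not isolated)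
Conditions: LiN(iPr)2, Me3SiCl, THF, −78 °C; then Pd(OAc)2 (10 mol %), O2 (1 atm), DMSO, rt
Reagents that add atoms: none
Why: Saegusa–Ito dehydrogenation, in which kinetic deprotonation on the side remote from the substituent gives the less substituted silyl enol ether and palladium diacetate converts it into the enone without touching the stereocentre.

Step 3
Reactants: 5 (R)-5-(prop-1-en-2-yl)cyclohex-2-en-1-one
Product: 6 (1R,4R,6R)-4-(prop-1-en-2-yl)-7-oxabicyclo[4.1.0]heptan-2-one
Conditions: 30% H2O2, NaOH (cat.), MeOH, 0 °C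
Reagents that add atoms: hydrogen peroxide, OO
Why: Weitz–Scheffer nucleophilic epoxidation, in which hydroperoxide adds axially to the β-carbon anti to the isopropenyl group, so the epoxide (the future C11–O bond) is trans to the C13 substituent.

Step 4
Reactants: 6 (1R,4R,6R)-4-(prop-1-en-2-yl)-7-oxabicyclo[4.1.0]heptan-2-one
Product: 8 (3R,5S)-3-hydroxy-5-(prop-1-en-2-yl)cyclohex-1-ene-1-carbaldehyde, via enol ether 7 (not isolated)
Conditions: Ph3P(CH2OMe)Cl, KN(SiMe3)2, THF, 0 °C → rt; then 1 M HCl, THF, rt
Reagents that add atoms: (methoxymethyl)triphenylphosphonium chloride, COC[P+](c1ccccc1)(c1ccccc1)c1ccccc1.[Cl-]; water, O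
Why: Wittig methoxymethylenation followed by acid hydrolysis, in which the enol ether opens the adjacent epoxide at its allylic C–O bond to give the 4-hydroxy-2-enal; the C11–O bond is not broken, so the hydroxyl stays trans to the isopropenyl group.

Step 5
Reactants: 9 methyl 3-oxocyclohex-1-ene-1-carboxylate
Product: 11 methyl (R)-1-methyl-3-[(trimethylsilyl)oxy]cyclohex-2-ene-1-carboxylate, via aluminium enolate 10 (not isolated)
Conditions: Me3Al, Cu(O2CC4H3S) (2 mol %), chiral phosphoramidite ligand (4 mol %), Et2O, −30 °C; then Me3SiOTf, THF, −30 → 0 °C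
Reagents that add atoms: trimethylaluminium, C[Al](C)C; trimethylsilyl trifluoromethanesulfonate, C[Si](C)(C)OS(=O)(=O)C(F)(F)F
Why: copper-catalysed asymmetric conjugate addition of methyl to the ester-bearing β-carbon creates the C4 quaternary centre under ligand control, and silylation of the regiodefined enolate fixes the enol ether toward C5.

Step 6
Reactants: 11 methyl (R)-1-methyl-3-[(trimethylsilyl)oxy]cyclohex-2-ene-1-carboxylate
Product: 13 (3aS,7aR)-7a-methylhexahydro-2-benzofuran-1,4-dione, via hydroxymethyl ketone 12 (not isolated)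
Conditions: 37% aq. HCHO, Yb(OTf)3 (10 mol %), THF, rt; then camphorsulfonic acid (10 mol %), toluene, 80 °C
Reagents that add atoms: formaldehyde, C=O
Why: aqueous Mukaiyama aldol reaction with formaldehyde puts C6 on C5 and acid-catalysed lactonization onto the C19 ester follows; C5 epimerizes through the ketone enol and only the cis isomer closes the five-membered lactone, so C6 ends cis to C19.

Step 7
Reactants: 13 (3aS,7aR)-7a-methylhexahydro-2-benzofuran-1,4-dione
Product: 14 (3aS,7aR)-7a-methyl-4-methylidenehexahydro-2-benzofuran-1(3H)-one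
Conditions: Zn, CH2Br2, TiCl4, THF, 0 °C → rt
Reagents that add atoms: dibromomethane, BrCBr
Why: Takai–Lombardo methylenation is non-basic and ketone-selective, so the lactone and the C5 centre next to a β-acyloxy group survive.

Step 8
Reactants: 14 (3aS,7aR)-7a-methyl-4-methylidenehexahydro-2-benzofuran-1(3H)-one
Product: 15 (3aS,4R,7aR)-4-hydroxy-4,7a-dimethylhexahydro-2-benzofuran-1(3H)-one
Conditions: Mn(dpm)3 (5 mol %), PhSiH3, O2 (1 atm), iPrOH/CH2Cl2, 0 °C → rt
Reagents that add atoms: dioxygen, O=O
Why: Mukaiyama hydration (hydrogen-atom transfer, Markovnikov) gives the tertiary alcohol carrying the C20 methyl, oxygen trapping the radical on the face away from the lactone ring so that the hydroxyl is trans to both acyl groups.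

Step 9
Reactants: 15 (3aS,4R,7aR)-4-hydroxy-4,7a-dimethylhexahydro-2-benzofuran-1(3H)-one
Product: 17 (1R,2R,3R)-3-hydroxy-1,3-dimethylcyclohexane-1,2-dicarboxylic acid, via sodium carboxylate 16 (not isolated)
Conditions: NaOH, H2O/MeCN, rt; then phosphate buffer (pH 6.7), TEMPO (cat.), NaOCl (cat.), NaClO2, 35 °C; then HCl to pH 2
Reagents that add atoms: sodium hydroxide, [Na+].[OH-]; sodium chlorite, [Na+].[O-]Cl=O
Why: saponification of the lactone and TEMPO/chlorite oxidation of the freed primary alcohol in the same pot, before relactonization, turns C6 into the carboxylic acid without touching a stereocentre.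

Step 10
Reactants: 17 (1R,2R,3R)-3-hydroxy-1,3-dimethylcyclohexane-1,2-dicarboxylic acid
Product: 18 (3aR,4R,7aR)-4-hydroxy-4,7a-dimethylhexahydro-2-benzofuran-1,3-dione
Conditions: DCC, THF, 0 °C → rt
Reagents that add atoms: none
Why: carbodiimide dehydration of the cis-1,2-diacid gives the five-membered cyclic anhydride, and the tertiary hydroxyl, trans to both carbonyls, cannot acylate intramolecularly.

Step 11
Reactants: 18 (3aR,4R,7aR)-4-hydroxy-4,7a-dimethylhexahydro-2-benzofuran-1,3-dione; 8 (3R,5S)-3-hydroxy-5-(prop-1-en-2-yl)cyclohex-1-ene-1-carbaldehyde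
Product: 19 (1R,2R,3R)-2-({[(1R,5S)-3-formyl-5-(prop-1-en-2-yl)cyclohex-2-en-1-yl]oxy}carbonyl)-3-hydroxy-1,3-dimethylcyclohexane-1-carboxylic acid
Conditions: DMAP, Et3N, CH2Cl2, rt
Reagents that add atoms: none
Why: DMAP-mediated alcoholysis of the cyclic anhydride should occur at the carbonyl on the tertiary carbon (C6) rather than at the one on the quaternary carbon (C19), with retention at C11, giving the ester that becomes the temporary lactone.

Step 12
Reactants: 19 C6 ester / C19 acid from step 11
Product: 20 2-(trimethylsilyl)ethyl ester of 19 at C19 (ring-C ester at C6, free tertiary alcohol at C10)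
Conditions: Me3SiCH2CH2OH, PPh3, DIAD, THF, 0 °C → rt
Reagents that add atoms: 2-(trimethylsilyl)ethanol, C[Si](C)(C)CCO
Why: Mitsunobu esterification in which the hindered C19 carboxylate is the nucleophile toward the activated primary alcohol; the ester keeps this carboxylate from being oxidized in step 15.

Step 13
Reactants: 20 diester with isopropenyl group
Product: 21 analogue of 20 with a 3-chloroprop-1-en-2-yl group on C13
Conditions: NCS, PhSeCl (10 mol %), CH2Cl2, rt
Reagents that add atoms: N-chlorosuccinimide, O=C1CCC(=O)N1Cl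
Why: selenium-catalysed ene-type allylic chlorination of the electron-rich 1,1-disubstituted alkene with double-bond shift gives the 2-(chloromethyl)allyl unit, while the electron-poor enal alkene does not react.

Step 14
Reactants: 21 allylic chloride with free tertiary alcohol
Product: 23 caesium oxalate of the tertiary alcohol of 21, via methyl oxalate 22 (not isolated)
Conditions: MeO2CCOCl, Et3N, DMAP (cat.), CH2Cl2, 0 °C → rt; then CsOH·H2O (1.0 equiv), THF/H2O, 0 °C
Reagents that add atoms: methyl chlorooxoacetate, COC(=O)C(=O)Cl; caesium hydroxide, [Cs+].[OH-]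
Why: acylation of the tertiary alcohol and chemoselective half-saponification of the highly electrophilic oxalate methyl ester give the caesium alkyl oxalate, a precursor of the tertiary C10 radical.

Step 15
Reactants: 23 caesium oxalate
Product: 25 2-(trimethylsilyl)ethyl (4R,5S,8R,9S,10S,11R,13S)-11-hydroxy-7-oxo-6,7-secokaur-16-ene-6,19-dioate 6,11-lactone, via caesium enolate 24 (not isolated)
Conditions: Ir[dF(CF3)ppy]2(dtbbpy)PF6 (2 mol %), anhydrous degassed DME/DMF, 4 Å sieves, 450 nm LEDs, 40 °C
Reagents that add atoms: none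
Why: Proposed new method: the excited iridium photocatalyst oxidizes the oxalate, two CO2 are lost to give the tertiary C10 radical, this adds through the ester tether to C9 (β-carbon of the enal), the α-formyl radical at C8 is reduced by the reduced photocatalyst to caesium enolate 24, and the enolate displaces the allylic chloride at C15 (an O-allylated enol ether would give the same aldehyde by Claisen rearrangement). The closest known reaction types are the photoredox Giese addition of tertiary radicals from caesium alkyl oxalates and decarboxylative radical addition–polar cyclization cascades of halide-tethered acceptors; their combination through an ester tether to close a bridged ring is not known. The lactone ring (C6–O–C11–C9–C10–C5) closes by 6-exo-trig radical cyclization and ring D (C8–C14–C13–C16–C15) by 5-exo-tet enolate alkylation forming C8–C15. C9 is controlled by the allylic C11–O tether, which delivers C10 to its own face (cis-fused lactone) and therefore trans to the C13 side chain; C10 is controlled by a chair-like transition state with C6 and the forming bond both equatorial on ring A, which puts the C20 methyl axial and cis to C19; C8 is controlled by the C13 side chain, since the enolate can only be alkylated on the face that carries it. The step needs the nucleophilic radical to choose the enal carbon over the chloromethyl-alkene, which polarity matching and intramolecularity secure, and it needs alkylation to beat protonation of the enolate, which the exclusion of water secures.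

Step 16
Reactants: 25 lactone aldehyde
Product: 27 (4R,5S,8R,9S,10S,11R,13S)-11-hydroxy-7-oxo-6,7-secokaur-16-ene-6,19-dioic acid, via acid lactone 26 (not isolated)
Conditions: Bu4NF, THF, rt; then LiOH, THF/H2O, rt; then 1 M HCl (pH 3)
Reagents that add atoms: lithium hydroxide, [Li+].[OH-]
Why: fluoride-induced fragmentation of the 2-(trimethylsilyl)ethyl ester frees the C19 acid and saponification opens the temporary lactone to the C6 acid and the C11 alcohol, C9 not being α to a carbonyl at this stage.

Step 17
Reactants: 27 hydroxy diacid aldehyde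
Product: 28 (4R,5S,8R,9S,10S,13S)-7,11-dioxo-6,7-secokaur-16-ene-6,19-dioic acid (target)
Conditions: Dess–Martin periodinane, CH2Cl2, rt
Reagents that add atoms: none
Why: Dess–Martin oxidation of the C11 carbinol under neutral conditions gives the ketone without enolizing C9 and leaves the non-enolizable neopentyl aldehyde untouched.

**Compound list**

1 | cyclohex-2-en-1-one | O=C1C=CCCC1 | starting material
2 | isopropenylboronic acid pinacol ester | CC(=C)B1OC(C)(C)C(C)(C)O1 | starting material
3 | (R)-3-(prop-1-en-2-yl)cyclohexan-1-one | O=C1CCC[C@@H](C(C)=C)C1 | intermediate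
4 | (R)-trimethyl{[5-(prop-1-en-2-yl)cyclohex-1-en-1-yl]oxy}silane | C[Si](C)(C)OC1=CCC[C@@H](C(C)=C)C1 | intermediate
5 | (R)-5-(prop-1-en-2-yl)cyclohex-2-en-1-one | O=C1C=CC[C@@H](C(C)=C)C1 | intermediate
6 | (1R,4R,6R)-4-(prop-1-en-2-yl)-7-oxabicyclo[4.1.0]heptan-2-one (epoxide trans to isopropenyl) | O=C1[C@@H]2O[C@@H]2C[C@@H](C(C)=C)C1 | intermediate
7 | 2-(methoxymethylidene)-4-(prop-1-en-2-yl)-7-oxabicyclo[4.1.0]heptane, E/Z mixture, ring configuration as in 6 | COC=C1[C@@H]2O[C@@H]2C[C@@H](C(C)=C)C1 | intermediate
8 | (3R,5S)-3-hydroxy-5-(prop-1-en-2-yl)cyclohex-1-ene-1-carbaldehyde (OH trans to isopropenyl) | O=CC1=C[C@H](O)C[C@@H](C(C)=C)C1 | intermediate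
9 | methyl 3-oxocyclohex-1-ene-1-carboxylate | COC(=O)C1=CC(=O)CCC1 | starting material
10 | dimethylaluminium enolate of methyl (R)-1-methyl-3-oxocyclohexane-1-carboxylate | COC(=O)[C@]1(C)CCCC(O[Al](C)C)=C1 | intermediate
11 | methyl (R)-1-methyl-3-[(trimethylsilyl)oxy]cyclohex-2-ene-1-carboxylate | COC(=O)[C@]1(C)CCCC(O[Si](C)(C)C)=C1 | intermediate
12 | methyl (1R)-2-(hydroxymethyl)-1-methyl-3-oxocyclohexane-1-carboxylate (both C2 epimers) | COC(=O)[C@]1(C)CCCC(=O)C1CO | intermediate
13 | (3aS,7aR)-7a-methylhexahydro-2-benzofuran-1,4-dione (cis-fused keto lactone) | O=C1OC[C@H]2C(=O)CCC[C@@]12C | intermediate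
14 | (3aS,7aR)-7a-methyl-4-methylidenehexahydro-2-benzofuran-1(3H)-one | O=C1OC[C@H]2C(=C)CCC[C@@]12C | intermediate
15 | (3aS,4R,7aR)-4-hydroxy-4,7a-dimethylhexahydro-2-benzofuran-1(3H)-one | O=C1OC[C@H]2[C@](C)(O)CCC[C@@]12C | intermediate
16 | sodium 3-hydroxy-2-(hydroxymethyl)-1,3-dimethylcyclohexane-1-carboxylate (ring-opened 15) | [Na+].[O-]C(=O)[C@]1(C)CCC[C@@](C)(O)[C@@H]1CO | intermediate
17 | (1R,2R,3R)-3-hydroxy-1,3-dimethylcyclohexane-1,2-dicarboxylic acid | OC(=O)[C@]1(C)CCC[C@@](C)(O)[C@@H]1C(=O)O | intermediate
18 | (3aR,4R,7aR)-4-hydroxy-4,7a-dimethylhexahydro-2-benzofuran-1,3-dione | O=C1OC(=O)[C@H]2[C@](C)(O)CCC[C@@]12C | intermediate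
19 | (1R,2R,3R)-2-({[(1R,5S)-3-formyl-5-(prop-1-en-2-yl)cyclohex-2-en-1-yl]oxy}carbonyl)-3-hydroxy-1,3-dimethylcyclohexane-1-carboxylic acid | O=CC1=C[C@H](OC(=O)[C@H]2[C@](C)(O)CCC[C@@]2(C)C(=O)O)C[C@@H](C(C)=C)C1 | intermediate
20 | 2-(trimethylsilyl)ethyl ester of 19 at C19 | O=CC1=C[C@H](OC(=O)[C@H]2[C@](C)(O)CCC[C@@]2(C)C(=O)OCC[Si](C)(C)C)C[C@@H](C(C)=C)C1 | intermediate
21 | analogue of 20 with 3-chloroprop-1-en-2-yl in place of isopropenyl | O=CC1=C[C@H](OC(=O)[C@H]2[C@](C)(O)CCC[C@@]2(C)C(=O)OCC[Si](C)(C)C)C[C@@H](C(CCl)=C)C1 | intermediate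
22 | methyl oxalate of the tertiary alcohol of 21 | O=CC1=C[C@H](OC(=O)[C@H]2[C@](C)(OC(=O)C(=O)OC)CCC[C@@]2(C)C(=O)OCC[Si](C)(C)C)C[C@@H](C(CCl)=C)C1 | intermediate
23 | caesium oxalate of the tertiary alcohol of 21 | [Cs+].O=CC1=C[C@H](OC(=O)[C@H]2[C@](C)(OC(=O)C(=O)[O-])CCC[C@@]2(C)C(=O)OCC[Si](C)(C)C)C[C@@H](C(CCl)=C)C1 | intermediate
24 | caesium enolate of the ring-closed lactone aldehyde (C9–C10 formed, ring D still open) | [Cs+].[O-]C=C1C[C@H](C(CCl)=C)C[C@H]2OC(=O)[C@@H]3[C@](C)(C(=O)OCC[Si](C)(C)C)CCC[C@@]3(C)[C@@H]12 | intermediate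
25 | 2-(trimethylsilyl)ethyl (4R,5S,8R,9S,10S,11R,13S)-11-hydroxy-7-oxo-6,7-secokaur-16-ene-6,19-dioate 6,11-lactone | C=C1C[C@]2(C=O)C[C@H]1C[C@H]3OC(=O)[C@@H]4[C@](C)(C(=O)OCC[Si](C)(C)C)CCC[C@@]4(C)[C@@H]23 | intermediate
26 | (4R,5S,8R,9S,10S,11R,13S)-11-hydroxy-7-oxo-6,7-secokaur-16-ene-6,19-dioic acid 6,11-lactone | C=C1C[C@]2(C=O)C[C@H]1C[C@H]3OC(=O)[C@@H]4[C@](C)(C(=O)O)CCC[C@@]4(C)[C@@H]23 | intermediate
27 | (4R,5S,8R,9S,10S,11R,13S)-11-hydroxy-7-oxo-6,7-secokaur-16-ene-6,19-dioic acid | C=C1C[C@]2(C=O)C[C@H]1C[C@@H](O)[C@H]2[C@]1(C)CCC[C@@](C)(C(=O)O)[C@H]1C(=O)O | intermediate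
28 | (4R,5S,8R,9S,10S,13S)-7,11-dioxo-6,7-secokaur-16-ene-6,19-dioic acid | C=C1C[C@]2(C=O)C[C@H]1CC(=O)[C@H]2[C@]1(C)CCC[C@@](C)(C(=O)O)[C@H]1C(=O)O | target

**Totals**

Total step count: 17 (steps 1–4 ring C, steps 5–10 ring A, steps 11–17 after union).
Longest linear sequence: 13 steps (steps 5–17).

**Steps most likely to fail**

1. Step 15 (Proposed new method). What may go wrong: the enolate is protonated or consumed intermolecularly before it alkylates, because ring C must leave its chair to bring the chloromethyl-allyl arm over C8 while the lactone is intact; the s-cis ester rotamer needed for the 6-exo step also slows capture of the radical. Fallback with known chemistry: from 23, the same photoredox Giese cyclization is run in wet solvent (H2O, 10 equiv) so that the enolate is protonated to lactone aldehyde F1; ring D is then closed separately by intramolecular alkylation of the aldehyde enolate (KOtBu, THF, −78 → 0 °C), which returns to 25.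

2. Step 6. What may go wrong: dehydration of the β-hydroxy ketone to the exo-methylene ketone under the acid used for lactonization, or incomplete epimerization at C5. Fallback: from 11, MeLi (THF, 0 °C) and then benzyl chloromethyl ether give benzyloxymethyl ketone F2; hydrogenolysis (H2, Pd/C, EtOAc) gives 12 free of formaldehyde and Lewis acid, and mild TsOH in toluene closes the lactone with epimerization, returning to 13.

3. Step 11. What may go wrong: slow or unselective acylation (attack at the C19 carbonyl, or no reaction), since both anhydride carbonyls are hindered. Fallback: the carbinol is inverted first and the ester is made by carboxylate SN2 instead of acyl transfer. From 8, a Mitsunobu reaction with 4-nitrobenzoic acid gives inverted ester F3, methanolysis (K2CO3, MeOH) gives cis hydroxy enal F4, and a second Mitsunobu reaction of F4 with diacid 17 (the less hindered C6 acid reacts, with inversion at C11) returns to 19.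

Further compounds
F1 | step 15 | 2-(trimethylsilyl)ethyl ester lactone aldehyde with C8–H and intact 2-(chloromethyl)allyl group (C9–C10 formed, ring D open, both C8 epimers) | O=CC1C[C@H](C(CCl)=C)C[C@H]2OC(=O)[C@@H]3[C@](C)(C(=O)OCC[Si](C)(C)C)CCC[C@@]3(C)[C@@H]12
F2 | step 6 | methyl (1R)-2-[(benzyloxy)methyl]-1-methyl-3-oxocyclohexane-1-carboxylate (both C2 epimers) | COC(=O)[C@]1(C)CCCC(=O)C1COCc1ccccc1
F3 | step 11 | (1S,5S)-3-formyl-5-(prop-1-en-2-yl)cyclohex-2-en-1-yl 4-nitrobenzoate | O=CC1=C[C@@H](OC(=O)c2ccc([N+](=O)[O-])cc2)C[C@@H](C(C)=C)C1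
F4 | step 11 | (3S,5S)-3-hydroxy-5-(prop-1-en-2-yl)cyclohex-1-ene-1-carbaldehyde (OH cis to isopropenyl) | O=CC1=C[C@@H](O)C[C@@H](C(C)=C)C1
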